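The readings stem from a simulated flask on assumed constants; noise was put on by code.

An exposure of 26.4 mM·min is what I got by adding up [starting material] over time through the ochre run, up to its last reading at 5.00 min, and I reckoned theta from that area.

| flask | starting material | coupling partner | protic impurity | initiator | remark | time |
|---|---|---|---|---|---|---|
| ochre | 10 mM | 11 mM | 5 mM | 98 µM | run made earlier |  |
| red | 10 mM | 11 mM | 5 mM | 150 µM | run made earlier |  |
| alpha | 10 mM (fed, over 4.00 min) | 11.0 mM | 5.00 mM | 98 µM | all but starting material at the start; starting material goes in evenly over 4.00 min, the run ends at 8.0 min | 8.0 min |
| theta | 10 mM | 11.0 mM | 5.00 mM | 98 µM | a closed flask charged with all of it at once and left for 8.0 min | 8.0 min |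
| zeta | 10 mM | 11.0 mM (fed, over 4.00 min) | 5.00 mM | 98 µM | all but coupling partner at the start; coupling partner goes in evenly over 4.00 min, the run ends at 8.0 min | 8.0 min |
| eta | 10 mM | 11.0 mM | 5.00 mM | 98 µM | a single well-mixed tank run continuously and read at steady state, 8.0 min in it on average |  |

- ochre (time / min: product / %, starting material / %): 1.00: 12.6, 72.9; 2.00: 18.4, 52.0; 3.00: 26.2, 41.9; 4.00: 30.2, 33.4; 5.00: 35.0, 27.4
- red (time / s: product / %, starting material / %): 10.0: 2.8, 92.6; 25.0: 5.8, 84.0; 40.0: 8.7, 76.4; 60.0: 13.6, 67.5; 90.0: 18.2, 55.9

(each reading ± 1 percentage point)

- the set-up with the highest amount of product at the outlet or at the end, in percent of the starting material put in ("none" if the first two lie within 2 percentage points) (alpha / theta / zeta / eta / none)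
- amount of product at the outlet or at the end, in percent of the starting material put in, alpha
- amount of product at the outlet or at the end, in percent of the starting material put in, theta
- amount of product at the outlet or at the end, in percent of the starting material put in, zeta
- amount of product at the outlet or at the end, in percent of the starting material put in, eta

- the stated concentrations are those of everything mixed, before any reaction; amounts are the same in each set-up
- what was read earlier has a scatter of 1 percentage point, one standard deviation
- the feed brings no volume worth counting
- the earlier runs were made in a closed, stirred flask

I took product to form at a pseudo-first-order rate in [starting material], so product made equals a constant times exposure. Dividing the last ochre reading by the exposure gave the yield constant, the product made per unit of exposure, 0.133 min⁻¹. The same division on the red run gave 0.161 min⁻¹, a ratio of 1.21, close to the square root of the initiator ratio, 1.24, so I scaled the constant that way.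

I counted the starting material missing from the ochre balance as lost to the protic impurity, one for one, which by my reckoning put [protic impurity] at 1.24 mM at the last ochre reading. Taking that loss as first order in each of the two, the logarithmic fall of [protic impurity] grows in proportion to exposure, and this gave a first-order loss constant for starting material, at that [protic impurity], of 0.0655 min⁻¹.

Theta is the ochre charge left until 8.0 min. Holding the two constants at these values, I integrated the exponential tail of [starting material] from the last ochre reading onward, which added 6.20 mM·min of exposure, so I expected 43.2% of product in theta.

The forecast named theta as best, with 33% for alpha, 42.5% for theta, 37% for zeta and 32% for eta, reasoning that “the intermediate partitions between partner and impurity”.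

The flasks gave 37.2% for alpha, 43.3% for theta, 37.0% for zeta and 35.0% for eta, so theta was best.

    initiator → 2 initiating radical (k = 8.16 × 10⁻⁴ s⁻¹)
    starting material + initiating radical ⇌ chain carrier (K = 6.31 × 10⁵ L mol⁻¹, k = 1.28 × 10⁵ L mol⁻¹ s⁻¹)
    coupling partner + chain carrier → product + initiating radical (k = 2.10 × 10⁵ L mol⁻¹ s⁻¹)
    2 initiating radical → ended chains A (k = 2.00 × 10⁸ L mol⁻¹ s⁻¹)
    2 chain carrier → ended chains B (k = 1.80 × 10⁸ L mol⁻¹ s⁻¹)
    starting material + protic impurity → quenched substrate (k = 0.911 L mol⁻¹ s⁻¹)

The neighbouring flask was theta with 0.17 mM of initiator. Its protic impurity ended at 22% of its own charge, and from that logarithm I reckoned an exposure of 29.0 mM·min. The square root scaled the yield constant to 0.175 min⁻¹, and the product of the two came to 50.7%. That neighbouring flask gave 50.4% of product, with 10% of its starting material left.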